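## Retrosynthetic overview

- The strategy rests on C8: in ring B (C5–C6–C7–C8–C1–C9) of the bicyclo[3.3.1]nonane it is a gem-dimethyl quaternary carbon bonded to the prenyl-bearing C7 and to the prenyl bridgehead C1. Cutting C7–C8 opens ring B to a cyclohexanone (ring A) with isopropenyl on C1 and 2-bromoallyl on C5; the alkene CH2 becomes the second methyl.
- Late disconnections on the bicycle: C3–aroyl (C3 lithiation/acylation), C5–geranyl (bridgehead lithiation), C4=O (enone β-borylation/oxidation), C7 endo-prenyl (exo-face hydroboration of C7=CH2, then B-alkyl Suzuki coupling).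
- Ring B is closed by a reductive 6-exo Heck reaction; C2 travels through it as a TBS ether and is returned to the ketone afterwards.
- The Heck precursor comes from 2-isopropenyl-2-prenylcyclohexane-1,3-dione: CBS desymmetrising reduction fixes C1, then silylation and C5 alkylation with 2,3-dibromopropene. The dione comes from 3-ethoxycyclohexenone (bromination, Suzuki, hydrolysis, Tsuji–Trost prenylation).
- Ring order: ring A is bought (as the vinylogous ester); ring B is formed in step 8.

Key step: step 8

Assumption (tautomers): the target is drawn as the C4-enol/C2-keto form of a 2,4,9-trione whose enol forms interconvert; the last step delivers this equilibrating trione.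

Assumption (step 5): hydride is taken to add anti to the α-branched isopropenyl group of 7, so that (S)-Me-CBS gives the (2R,3R) alcohol as the major diastereomer; if 7 prefers attack anti to prenyl, (R)-Me-CBS gives the same C2 series as its C3 epimer, which serves equally.

Atom numbers C1–C9 below are those of the target bicycle (C1 prenyl bridgehead, C5 geranyl bridgehead, C9 bridging ketone).

## Route

Step 1
Reactants: 1 3-ethoxycyclohex-2-en-1-one
Product: 2 2-bromo-3-ethoxycyclohex-2-en-1-one
Conditions: NBS, CH2Cl2, 0 °C → rt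
Reagents that add atoms: N-bromosuccinimide, BrN1C(=O)CCC1=O
Why: electrophilic α-bromination of a β-alkoxy enone; the enol-ether α-carbon is the only nucleophilic carbon of 1.

Step 2
Reactants: 2 2-bromo-3-ethoxycyclohex-2-en-1-one; 3 isopropenylboronic acid pinacol ester
Product: 4 3-ethoxy-2-(prop-1-en-2-yl)cyclohex-2-en-1-one
Conditions: Pd(OAc)2 (3 mol %), SPhos (6 mol %), K3PO4, toluene/H2O, 80 °C
Reagents that add atoms: none
Why: Suzuki–Miyaura coupling of an α-bromo enone with an alkenylboronate should place the isopropenyl group on the future C1 without touching the vinylogous ester.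

Step 3
Reactants: 4 3-ethoxy-2-(prop-1-en-2-yl)cyclohex-2-en-1-one
Product: 5 3-hydroxy-2-(prop-1-en-2-yl)cyclohex-2-en-1-one (enol form of 2-isopropenylcyclohexane-1,3-dione)
Conditions: 1 M HCl, THF, 0 °C, short contact; extracted and used at once
Reagents that add atoms: water, O
Why: acid hydrolysis of a vinylogous ester; the dienol is kept cold and used directly because hydration of the isopropenyl group followed by retro-aldol loss of acetone is its decomposition path.

Step 4
Reactants: 5 3-hydroxy-2-(prop-1-en-2-yl)cyclohex-2-en-1-one; 6 prenyl acetate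
Product: 7 2-(3-methylbut-2-en-1-yl)-2-(prop-1-en-2-yl)cyclohexane-1,3-dione (achiral, prochiral at C2)
Conditions: Pd(PPh3)4 (5 mol %), DBU, toluene, 60 °C
Reagents that add atoms: none
Why: Tsuji–Trost allylation; the dione enolate should attack the π-prenylpalladium at its unsubstituted terminus through the α-carbon, and any O-prenyl product re-ionises and funnels to the C-alkylated quaternary dione.

Step 5
Reactants: 7 2-(3-methylbut-2-en-1-yl)-2-(prop-1-en-2-yl)cyclohexane-1,3-dione
Product: 8 (2R,3R)-3-hydroxy-2-(3-methylbut-2-en-1-yl)-2-(prop-1-en-2-yl)cyclohexan-1-one (OH cis to isopropenyl)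
Conditions: (S)-Me-CBS (0.2 equiv), catecholborane (1.1 equiv), toluene, −78 → −40 °C; MeOH quench, aq. NaOH wash; the minor (2S,3R) diastereomer is removed by chromatography and returned to 7 with Dess–Martin periodinane
Reagents that add atoms: none
Why: Corey–Bakshi–Shibata desymmetrising mono-reduction; the catalyst should set the (3R) carbinol at whichever carbonyl reacts (quaternary carbon as the large group), and the quaternary C2 becomes stereogenic by reduction of the carbonyl whose catalyst-preferred face is remote from the isopropenyl group, so the wanted alcohol and its C2 epimer are separable diastereomers, each of high enantiomeric purity.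

Step 6
Reactants: 8 (2R,3R)-3-hydroxy-2-prenyl-2-isopropenylcyclohexan-1-one
Product: 9 (2R,3R)-3-[(tert-butyldimethylsilyl)oxy]-2-(3-methylbut-2-en-1-yl)-2-(prop-1-en-2-yl)cyclohexan-1-one
Conditions: TBSOTf, 2,6-lutidine, CH2Cl2, −78 → 0 °C
Reagents that add atoms: tert-butyldimethylsilyl triflate, CC(C)(C)[Si](C)(C)OS(=O)(=O)C(F)(F)F
Why: silylation of a hindered secondary alcohol with the silyl triflate; the ether blocks retro-aldol cleavage and leaves C9 as the only carbonyl, so the next enolisation is unambiguous.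

Step 7
Reactants: 9 (2R,3R)-3-(TBSO)-2-prenyl-2-isopropenylcyclohexan-1-one; 10 2,3-dibromopropene
Product: 11 (2R,3R,6R)-6-(2-bromoprop-2-en-1-yl)-3-[(tert-butyldimethylsilyl)oxy]-2-(3-methylbut-2-en-1-yl)-2-(prop-1-en-2-yl)cyclohexan-1-one (bromoallyl cis to isopropenyl)
Conditions: LDA (commercial solution), THF, −78 °C; 10, DMPU, −78 → −20 °C; then NaOMe (cat.), MeOH, rt, separation of the C6 epimers, the (6S) epimer being re-equilibrated
Reagents that add atoms: none
Why: SN2 alkylation of the only possible ketone enolate (the other α-carbon is quaternary) at the allylic bromide of 10; C6 is epimerisable, so base equilibration and recycling should supply the cis epimer.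

Step 8
Reactants: 11 (2R,3R,6R)-6-(2-bromoallyl)-3-(TBSO)-2-prenyl-2-isopropenylcyclohexan-1-one
Product: 12 2-[(tert-butyldimethylsilyl)oxy]-8,8-dimethyl-7-methylidene-1-(3-methylbut-2-en-1-yl)bicyclo[3.3.1]nonan-9-one (C1 and C5 as in the target, C5–H, OTBS cis to C8)
Conditions: Pd(OAc)2 (10 mol %), PPh3 (25 mol %), HCO2Na (1.5 equiv), Et4NCl (1 equiv), DMF, 80 °C
Reagents that add atoms: none
Why: Pd(0) inserts into the C7–Br bond, the C7 vinylpalladium adds syn across the C1 isopropenyl alkene with C7 bonding to its internal carbon (new C7–C8 bond), and the neopentyl-type alkylpalladium, which has no β-hydrogen, exchanges bromide for formate, loses CO2 and reductively eliminates C–H, so that the former alkene CH2 becomes the second C8 methyl. The closest known reaction type is the intramolecular reductive (hydride-terminated) Heck cyclisation onto 1,1-disubstituted alkenes, an established way to all-carbon quaternary centres. Ring B (C5–C6–C7–C8–C1–C9) closes in the 6-exo-trig mode from the chair of ring A in which the C5 bromoallyl and C1 isopropenyl groups are 1,3-diaxial, which is possible only for the cis (6R) epimer. C8 carries two methyl groups and is not stereogenic; the bridgehead configurations at C1 and C5 are those of 11, C1 having been fixed in step 5 and C5 becoming locked because the one-carbon bridge can only span cis positions. The step needs 6-exo over 7-endo insertion and reaction at the isopropenyl and not the prenyl alkene: the exo preference of carbopalladation, the higher reactivity of the 1,1-disubstituted alkene and the trans position of the prenyl group secure both, while the silyl ether at C2 removes the enolisable C3 position (no palladium-enolate α-alkenylation, no retro-Claisen) and the sparingly soluble formate is the limiting hydride source, so that the vinylpalladium should cyclise before it is reduced. C7 leaves the step as an exocyclic methylene for step 9.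

Step 9
Reactants: 12 2-(TBSO)-8,8-dimethyl-7-methylidene-1-prenylbicyclo[3.3.1]nonan-9-one; 13 1-bromo-2-methylprop-1-ene
Product: 15 2-[(tert-butyldimethylsilyl)oxy]-8,8-dimethyl-1,7-bis(3-methylbut-2-en-1-yl)bicyclo[3.3.1]nonan-9-one (7-endo prenyl), via alkylborane 14 (not isolated)
Conditions: 9-BBN (1.5 equiv), THF, 0 °C → rt; then 13, PdCl2(dppf) (5 mol %), AsPh3, aq. K3PO4, DMF, 50 °C
Reagents that add atoms: none
Why: anti-Markovnikov hydroboration followed by B-alkyl Suzuki–Miyaura coupling; 9-BBN should take the 1,1-disubstituted alkene in preference to the trisubstituted prenyl alkene and the hindered C9 ketone, and deliver hydrogen to C7 from the exo face (the endo face is blocked by the C3 methylene of ring A), which places the new CH2 chain, and hence the prenyl group, endo as in the target.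

Step 10
Reactants: 15 2-(TBSO)-8,8-dimethyl-1,7-endo-diprenylbicyclo[3.3.1]nonan-9-one
Product: 16 2-hydroxy-8,8-dimethyl-1,7-bis(3-methylbut-2-en-1-yl)bicyclo[3.3.1]nonan-9-one (7-endo prenyl)
Conditions: HF·pyridine, THF/pyridine, 0 °C → rt
Reagents that add atoms: none
Why: fluoride cleavage of the silyl ether under buffered conditions that leave the prenyl groups alone; retro-aldol opening is not available because it would need a bridgehead enolate.

Step 11
Reactants: 16 2-hydroxy-8,8-dimethyl-1,7-endo-diprenylbicyclo[3.3.1]nonan-9-one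
Product: 18 8,8-dimethyl-1,7-bis(3-methylbut-2-en-1-yl)bicyclo[3.3.1]non-3-ene-2,9-dione (7-endo prenyl), via diketone 17 (not isolated)
Conditions: IBX (3 equiv), DMSO/fluorobenzene, rt, then 75 °C
Reagents that add atoms: none
Why: IBX oxidation of the alcohol to the C2 ketone and IBX α,β-dehydrogenation in the same flask; C3 is the only enolisable position (C1 is quaternary, C5 is a bridgehead), so the C3=C4 enone is the only possible product and cannot be oxidised further.

Step 12
Reactants: 18 8,8-dimethyl-1,7-endo-diprenylbicyclo[3.3.1]non-3-ene-2,9-dione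
Product: 20 4-hydroxy-8,8-dimethyl-1,7-bis(3-methylbut-2-en-1-yl)bicyclo[3.3.1]nonane-2,9-dione (OH trans to C6), via boronate 19 (not isolated)
Conditions: B2pin2, CuCl (5 mol %), DPEphos (5 mol %), NaOt-Bu (10 mol %), MeOH (2 equiv), THF, rt; then NaBO3·4H2O, THF/H2O, rt
Reagents that add atoms: sodium perborate (as Na[B(OH)3(OOH)]), [Na+].OO[B-](O)(O)O
Why: copper-catalysed conjugate borylation of the enone (isolated alkenes and the hindered C9 ketone are inert) from the open face anti to ring B, then perborate oxidation with retention; the C4 configuration is set by this facial preference and is erased in step 13.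

Step 13
Reactants: 20 4-hydroxy-8,8-dimethyl-1,7-endo-diprenylbicyclo[3.3.1]nonane-2,9-dione
Product: 21 4-hydroxy-8,8-dimethyl-1,7-bis(3-methylbut-2-en-1-yl)bicyclo[3.3.1]non-3-ene-2,9-dione (enol of the 2,4,9-trione)
Conditions: Dess–Martin periodinane, NaHCO3, CH2Cl2, 0 °C → rt
Reagents that add atoms: none
Why: Dess–Martin oxidation of a β-hydroxy ketone to the 1,3-diketone under buffered, non-basic conditions that avoid dehydration.

Step 14
Reactants: 21 4-hydroxy-8,8-dimethyl-1,7-endo-diprenylbicyclo[3.3.1]non-3-ene-2,9-dione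
Product: 22 4-methoxy-8,8-dimethyl-1,7-bis(3-methylbut-2-en-1-yl)bicyclo[3.3.1]non-3-ene-2,9-dione (7-endo prenyl)
Conditions: Me2SO4, K2CO3, acetone, 50 °C; the minor 2-methoxy regioisomer is separated and recycled by hydrolysis to 21
Reagents that add atoms: dimethyl sulfate, COS(=O)(=O)OC
Why: O-alkylation of the diketone enolate with a hard electrophile should occur mainly at the C4 oxygen, which flanks the C5–H bridgehead, since the C2 oxygen is shielded by the quaternary C1 and the C8 methyl groups.

Step 15
Reactants: 22 4-methoxy-8,8-dimethyl-1,7-endo-diprenylbicyclo[3.3.1]non-3-ene-2,9-dione; 23 geranyl bromide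
Product: 24 5-[(2E)-3,7-dimethylocta-2,6-dien-1-yl]-4-methoxy-8,8-dimethyl-1,7-bis(3-methylbut-2-en-1-yl)bicyclo[3.3.1]non-3-ene-2,9-dione
Conditions: LDA (commercial solution), THF, −78 °C; 23, −78 → −40 °C
Reagents that add atoms: none
Why: bridgehead lithiation of a bicyclo[3.3.1]nonane-2,4,9-trione enol ether with LDA (C5–H acidified by the C9 ketone and the adjacent methoxy-bearing sp2 carbon, lithium held by the methoxy oxygen) and SN2 alkylation; the bridgehead can only react with retention, so C5 has the target configuration.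

Step 16
Reactants: 25 3,4-dihydroxybenzoic acid
Product: 26 tert-butyldimethylsilyl 3,4-bis[(tert-butyldimethylsilyl)oxy]benzoate
Conditions: TBSCl (3.5 equiv), imidazole, DMF, rt
Reagents that add atoms: tert-butyldimethylsilyl chloride, CC(C)(C)[Si](C)(C)Cl
Why: exhaustive silylation of both phenols and the acid under standard imidazole conditions.

Step 17
Reactants: 26 tert-butyldimethylsilyl 3,4-bis(TBSO)benzoate
Product: 27 3,4-bis[(tert-butyldimethylsilyl)oxy]benzoyl chloride
Conditions: (COCl)2, DMF (cat.), CH2Cl2, 0 °C → rt; used crude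
Reagents that add atoms: oxalyl chloride, ClC(=O)C(Cl)=O
Why: conversion of a silyl ester into the acid chloride with the Vilsmeier reagent under neutral conditions (no HCl), so the aryl silyl ethers survive.

Step 18
Reactants: 24 5-geranyl-4-methoxy-8,8-dimethyl-1,7-endo-diprenylbicyclo[3.3.1]non-3-ene-2,9-dione; 27 3,4-bis(TBSO)benzoyl chloride
Product: 28 3-{3,4-bis[(tert-butyldimethylsilyl)oxy]benzoyl}-5-[(2E)-3,7-dimethylocta-2,6-dien-1-yl]-4-methoxy-8,8-dimethyl-1,7-bis(3-methylbut-2-en-1-yl)bicyclo[3.3.1]non-3-ene-2,9-dione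
Conditions: LiTMP (commercial), THF, −78 °C; then 27, −78 → −40 °C
Reagents that add atoms: none
Why: α-lithiation of the β-methoxy enone at C3 with the hindered amide (both bridgeheads are now quaternary) and C-acylation with the acid chloride, which reacts faster than the aryl silyl ethers.

Step 19
Reactants: 28 3-[3,4-bis(TBSO)benzoyl]-5-geranyl-4-methoxy-8,8-dimethyl-1,7-endo-diprenylbicyclo[3.3.1]non-3-ene-2,9-dione
Product: 29 CNP0160101.2, 3-(3,4-dihydroxybenzoyl)-5-[(2E)-3,7-dimethylocta-2,6-dien-1-yl]-4-hydroxy-8,8-dimethyl-1,7-bis(3-methylbut-2-en-1-yl)bicyclo[3.3.1]non-3-ene-2,9-dione (7-endo prenyl)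
Conditions: LiOH, 1,4-dioxane/H2O, 90 °C, argon; 1 M HCl work-up at 0 °C
Reagents that add atoms: lithium hydroxide, [Li+].[OH-]
Why: hydroxide addition–elimination at C4 of the acylated vinylogous ester releases the triketone enolate, and the same base cleaves both aryl silyl ethers; the all-basic deprotection avoids acid-induced cyclisation of the prenyl groups onto the enol, and no stereocentre is touched.

## Compound list

1 | 3-ethoxycyclohex-2-en-1-one | CCOC1=CC(=O)CCC1 | starting material
2 | 2-bromo-3-ethoxycyclohex-2-en-1-one | CCOC1=C(Br)C(=O)CCC1 | intermediate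
3 | isopropenylboronic acid pinacol ester | CC(=C)B1OC(C)(C)C(C)(C)O1 | starting material
4 | 3-ethoxy-2-(prop-1-en-2-yl)cyclohex-2-en-1-one | CCOC1=C(C(C)=C)C(=O)CCC1 | intermediate
5 | 3-hydroxy-2-(prop-1-en-2-yl)cyclohex-2-en-1-one | OC1=C(C(C)=C)C(=O)CCC1 | intermediate
6 | prenyl acetate (3-methylbut-2-en-1-yl acetate) | CC(C)=CCOC(C)=O | starting material
7 | 2-(3-methylbut-2-en-1-yl)-2-(prop-1-en-2-yl)cyclohexane-1,3-dione | CC(C)=CCC1(C(C)=C)C(=O)CCCC1=O | intermediate
8 | (2R,3R)-3-hydroxy-2-(3-methylbut-2-en-1-yl)-2-(prop-1-en-2-yl)cyclohexan-1-one | C1CC[C@@H](O)[C@@](CC=C(C)C)(C(C)=C)C1=O | intermediate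
9 | (2R,3R)-3-[(tert-butyldimethylsilyl)oxy]-2-(3-methylbut-2-en-1-yl)-2-(prop-1-en-2-yl)cyclohexan-1-one | C1CC[C@@H](O[Si](C)(C)C(C)(C)C)[C@@](CC=C(C)C)(C(C)=C)C1=O | intermediate
10 | 2,3-dibromopropene | BrCC(Br)=C | starting material
11 | (2R,3R,6R)-6-(2-bromoprop-2-en-1-yl)-3-[(tert-butyldimethylsilyl)oxy]-2-(3-methylbut-2-en-1-yl)-2-(prop-1-en-2-yl)cyclohexan-1-one | C=C(Br)C[C@H]1CC[C@@H](O[Si](C)(C)C(C)(C)C)[C@@](CC=C(C)C)(C(C)=C)C1=O | intermediate
12 | 2-[(tert-butyldimethylsilyl)oxy]-8,8-dimethyl-7-methylidene-1-(3-methylbut-2-en-1-yl)bicyclo[3.3.1]nonan-9-one (OTBS cis to C8) | [C@H]12CC(=C)C(C)(C)[C@](CC=C(C)C)([C@H](O[Si](C)(C)C(C)(C)C)CC1)C2=O | intermediate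
13 | 1-bromo-2-methylprop-1-ene | CC(C)=CBr | starting material
14 | 7-endo-[(9-borabicyclo[3.3.1]nonan-9-yl)methyl]-2-[(tert-butyldimethylsilyl)oxy]-8,8-dimethyl-1-(3-methylbut-2-en-1-yl)bicyclo[3.3.1]nonan-9-one | [C@H]12C[C@H](CB3C4CCCC3CCC4)C(C)(C)[C@](CC=C(C)C)([C@H](O[Si](C)(C)C(C)(C)C)CC1)C2=O | intermediate (not isolated)
15 | 2-[(tert-butyldimethylsilyl)oxy]-8,8-dimethyl-1,7-bis(3-methylbut-2-en-1-yl)bicyclo[3.3.1]nonan-9-one (7-endo) | [C@H]12C[C@H](CC=C(C)C)C(C)(C)[C@](CC=C(C)C)([C@H](O[Si](C)(C)C(C)(C)C)CC1)C2=O | intermediate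
16 | 2-hydroxy-8,8-dimethyl-1,7-bis(3-methylbut-2-en-1-yl)bicyclo[3.3.1]nonan-9-one (7-endo) | [C@H]12C[C@H](CC=C(C)C)C(C)(C)[C@](CC=C(C)C)([C@H](O)CC1)C2=O | intermediate
17 | 8,8-dimethyl-1,7-bis(3-methylbut-2-en-1-yl)bicyclo[3.3.1]nonane-2,9-dione (7-endo) | [C@H]12C[C@H](CC=C(C)C)C(C)(C)[C@](CC=C(C)C)(C(=O)CC1)C2=O | intermediate (not isolated)
18 | 8,8-dimethyl-1,7-bis(3-methylbut-2-en-1-yl)bicyclo[3.3.1]non-3-ene-2,9-dione (7-endo) | [C@H]12C[C@H](CC=C(C)C)C(C)(C)[C@](CC=C(C)C)(C(=O)C=C1)C2=O | intermediate
19 | 8,8-dimethyl-1,7-bis(3-methylbut-2-en-1-yl)-4-(4,4,5,5-tetramethyl-1,3,2-dioxaborolan-2-yl)bicyclo[3.3.1]nonane-2,9-dione (boron trans to C6) | [C@H]12C[C@H](CC=C(C)C)C(C)(C)[C@](CC=C(C)C)(C(=O)C[C@H]1B3OC(C)(C)C(C)(C)O3)C2=O | intermediate (not isolated)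
20 | 4-hydroxy-8,8-dimethyl-1,7-bis(3-methylbut-2-en-1-yl)bicyclo[3.3.1]nonane-2,9-dione (OH trans to C6) | [C@H]12C[C@H](CC=C(C)C)C(C)(C)[C@](CC=C(C)C)(C(=O)C[C@H]1O)C2=O | intermediate
21 | 4-hydroxy-8,8-dimethyl-1,7-bis(3-methylbut-2-en-1-yl)bicyclo[3.3.1]non-3-ene-2,9-dione | [C@H]12C[C@H](CC=C(C)C)C(C)(C)[C@](CC=C(C)C)(C(=O)C=C1O)C2=O | intermediate
22 | 4-methoxy-8,8-dimethyl-1,7-bis(3-methylbut-2-en-1-yl)bicyclo[3.3.1]non-3-ene-2,9-dione | [C@H]12C[C@H](CC=C(C)C)C(C)(C)[C@](CC=C(C)C)(C(=O)C=C1OC)C2=O | intermediate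
23 | geranyl bromide [(2E)-1-bromo-3,7-dimethylocta-2,6-diene] | CC(C)=CCC/C(C)=C/CBr | starting material
24 | 5-[(2E)-3,7-dimethylocta-2,6-dien-1-yl]-4-methoxy-8,8-dimethyl-1,7-bis(3-methylbut-2-en-1-yl)bicyclo[3.3.1]non-3-ene-2,9-dione | CC(C)=CCC/C(C)=C/C[C@]12C[C@H](CC=C(C)C)C(C)(C)[C@](CC=C(C)C)(C(=O)C=C1OC)C2=O | intermediate
25 | 3,4-dihydroxybenzoic acid | OC(=O)c1ccc(O)c(O)c1 | starting material
26 | tert-butyldimethylsilyl 3,4-bis[(tert-butyldimethylsilyl)oxy]benzoate | CC(C)(C)[Si](C)(C)OC(=O)c1ccc(O[Si](C)(C)C(C)(C)C)c(O[Si](C)(C)C(C)(C)C)c1 | intermediate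
27 | 3,4-bis[(tert-butyldimethylsilyl)oxy]benzoyl chloride | ClC(=O)c1ccc(O[Si](C)(C)C(C)(C)C)c(O[Si](C)(C)C(C)(C)C)c1 | intermediate
28 | 3-{3,4-bis[(tert-butyldimethylsilyl)oxy]benzoyl}-5-geranyl-4-methoxy-8,8-dimethyl-1,7-bis(3-methylbut-2-en-1-yl)bicyclo[3.3.1]non-3-ene-2,9-dione | CC(C)=CCC/C(C)=C/C[C@]12C[C@H](CC=C(C)C)C(C)(C)[C@](CC=C(C)C)(C(=O)C(C(=O)c3ccc(O[Si](C)(C)C(C)(C)C)c(O[Si](C)(C)C(C)(C)C)c3)=C1OC)C2=O | intermediate
29 | CNP0160101.2 | CC(C)=CCC/C(C)=C/C[C@]12C[C@H](CC=C(C)C)C(C)(C)[C@](CC=C(C)C)(C(=O)C(C(=O)c3ccc(O)c(O)c3)=C1O)C2=O | target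

## Step count and risks

Total step count: 19. Longest linear sequence: 17 (steps 1–15, 18, 19); steps 16–17 prepare the acid chloride.

Steps most likely to fail:

1. Step 8 (key step). The vinylpalladium may be reduced by formate before it reaches the alkene, because closure needs the 1,3-diaxial conformer of the cis epimer. C6 may also epimerise to the unreactive trans epimer under the basic conditions, and the neopentylpalladium may add to the new C7 methylene (cyclopropanation and ring expansion) before hydride capture. Fallback: starting from 9, alkylation with propargyl bromide (LDA, THF, −78 °C) would give the (2R,3R,6R)-6-propargyl ketone F1. A Trost-type reductive enyne cyclisation (Pd2(dba)3·CHCl3, AcOH, Et3SiH, toluene) would then generate the same C7 vinylpalladium by hydropalladation of the alkyne, without base or halide, insert 6-exo into the isopropenyl group and end by silane reduction. This returns to the route at 12.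

2. Step 5. The catalyst may discriminate poorly between the two enantiotopic carbonyls, whose flanking groups (isopropenyl, prenyl) are of similar size; little of the wanted diastereomer would then form. Over-reduction to the diol is a second loss. Fallback: starting from 7, NaBH4 (MeOH/CH2Cl2, −78 °C) would give, after removal of the trans diastereomer, the racemic cis hydroxy ketone F2. Lipase PS with vinyl acetate should acylate the (3R) enantiomer (quaternary carbon as the large, CH2 as the medium substituent) to the (1R,2R) acetate F3, which is separated from the unreacted (3S) alcohol; that alcohol is oxidised back to 7. K2CO3 in MeOH then returns to the route at 8.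

3. Step 9. Transmetalation of the hindered, β-branched alkylborane may be slow, so that protodeboronation or isomerisation wins, and the borane may reduce the C9 ketone. Fallback: starting from 12, alkylborane 14 is formed as before and oxidised with NaBO3 to the 7-endo hydroxymethyl compound F4. Dess–Martin oxidation would give the 7-endo aldehyde F5, and a Wittig reaction with salt-free isopropylidenetriphenylphosphorane (THF, −78 °C, to limit epimerisation at C7) would build the prenyl alkene by olefination instead of cross-coupling. This returns to the route at 15.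

Further compounds
F1 | step 8 | (2R,3R,6R)-3-[(tert-butyldimethylsilyl)oxy]-2-(3-methylbut-2-en-1-yl)-2-(prop-1-en-2-yl)-6-(prop-2-yn-1-yl)cyclohexan-1-one | C#CC[C@H]1CC[C@@H](O[Si](C)(C)C(C)(C)C)[C@@](CC=C(C)C)(C(C)=C)C1=O
F2 | step 5 | racemic (2R*,3R*)-3-hydroxy-2-(3-methylbut-2-en-1-yl)-2-(prop-1-en-2-yl)cyclohexan-1-one (both enantiomers) | C1CC[C@@H](O)[C@@](CC=C(C)C)(C(C)=C)C1=O.C1CC[C@H](O)[C@](CC=C(C)C)(C(C)=C)C1=O
F3 | step 5 | (1R,2R)-2-(3-methylbut-2-en-1-yl)-3-oxo-2-(prop-1-en-2-yl)cyclohexyl acetate | C1CC[C@@H](OC(C)=O)[C@@](CC=C(C)C)(C(C)=C)C1=O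
F4 | step 9 | 2-[(tert-butyldimethylsilyl)oxy]-7-endo-(hydroxymethyl)-8,8-dimethyl-1-(3-methylbut-2-en-1-yl)bicyclo[3.3.1]nonan-9-one | [C@H]12C[C@H](CO)C(C)(C)[C@](CC=C(C)C)([C@H](O[Si](C)(C)C(C)(C)C)CC1)C2=O
F5 | step 9 | 2-[(tert-butyldimethylsilyl)oxy]-8,8-dimethyl-1-(3-methylbut-2-en-1-yl)-9-oxobicyclo[3.3.1]nonane-7-endo-carbaldehyde | [C@H]12C[C@H](C=O)C(C)(C)[C@](CC=C(C)C)([C@H](O[Si](C)(C)C(C)(C)C)CC1)C2=O
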